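The runs stem from a simulated flask from invented constants, and the scatter is random.

The constants to start from are the charges: 0.20 M of substrate, 0.180 M of partner and 0.0400 M of protic impurity, the same in noon, autumn, dawn and dusk, which differ in how things go in.

| flask | substrate | partner | protic impurity | remark | time |
|---|---|---|---|---|---|
| alpha | 0.20 M | 0.18 M | 0.040 M | run made earlier |  |
| delta | 0.20 M | 0.27 M | 0.040 M | run made earlier |  |
| noon | 0.20 M | 0.180 M (fed, over 8.0 h) | 0.0400 M | all else is in the flask from the start; the feed brings no volume worth counting | 12 h |
| autumn | 0.20 M | 0.180 M | 0.0400 M | everything together at the start | 12 h |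
| dawn | 0.20 M (fed, over 8.0 h) | 0.180 M | 0.0400 M | all else is in the flask from the start; the feed brings no volume worth counting | 12 h |
| dusk | 0.20 M (in portions, 2, over 8.0 h) | 0.180 M | 0.0400 M | first portion at the start, last at 8.0 h | 12 h |

| run | time / h | product / % | substrate / % |
|---|---|---|---|
| alpha | 0.667 | 54.4 | 45.5 |
| alpha | 2.00 | 70.5 | 28.5 |
| alpha | 3.00 | 75.8 | 25.2 |
| alpha | 5.00 | 76.4 | 25.0 |
| alpha | 8.00 | 76.4 | 23.7 |
| delta | 0.200 | 36.8 | 62.7 |
| delta | 0.333 | 47.9 | 52.8 |
| delta | 0.667 | 61.9 | 38.8 |
| delta | 1.33 | 74.7 | 24.9 |
| delta | 2.50 | 83.5 | 17.0 |

(readings scatter by 0.5 percentage points)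

- a reading or a percentage of product counts all its forms, free or not

- which flask leads in amount of product, in percent of the substrate charged ("all alike" within 1.5 percentage points) (noon / autumn / dawn / dusk / all alike)
- how much product is there at the end, in percent of the substrate charged: noon
- how much product is there at the end, in percent of the substrate charged: autumn
- how much product is there at the end, in percent of the substrate charged: dawn
- how much product is there at the end, in percent of the substrate charged: dusk

Alpha, autumn's recipe, stops near 76.4% of product with 25.0% of substrate left, so you can read partner as the limiting reagent and bracket each flask by where partner goes. From above, if partner went to product and nowhere else, you get 90.0%. From below, let the impurity take its whole charge of partner, one for one; that gives 70.0%, the floor yield: c(partner) less c(protic impurity), divided by c(substrate).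

Now tighten it. Alpha's plateau reading means about 0.0272 M of partner was lost, less than the impurity charge, at a starting ratio of substrate to impurity of 5.00. In dawn that ratio starts at zero, with partner and impurity together from the start and the substrate fed in over 8.0 h. In dusk, the partner beyond the first portion, 0.0800 M, exceeds the impurity. So my own reckoning puts dawn and dusk on the floor, autumn at alpha's plateau, and noon at that mark or over it, below the ceiling.

The forecast leads with noon at 79%, with autumn at 76.4%. It holds that “all impurity is consumed, capping product near 70%”, yet sets dawn at 67% and dusk at 68%, both under my floor.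

The flasks give 80.4% for noon, which leads, 75.8% for autumn, 70.0% for dawn and 70.0% for dusk.

    partner + protic impurity → quenched reagent (k = 0.00410 M⁻¹ s⁻¹)
    substrate + partner → product, rate k2*[substrate]^2*[partner]^0.5 (k = 0.00940 M⁻¹·⁵ s⁻¹)
    crystals ⇌ product, rate k3*(cs3 - [product]) while solid is left; crystals form when [product] > cs3 (solubility = 3.10 mM, k = 0.00390 s⁻¹)
    partner + product ⇌ idle adduct, settled at all times (K = 22.0 M⁻¹)

In dawn at 12.0 h, the impurity is down to 0.00683% of its charge, quenched reagent stands at 0.0400 M, partner at 0%, and product sits on the floor yield of 70.0%, with 68.5% as crystals counted inside it. Now take the neighbour, dawn with 0.068 M of protic impurity. The extra impurity, divided by c(substrate), lowers the floor yield from 70.0% to 56.0%. That flask ends with 0.0773% of its impurity left, 44.0% of substrate and 56.0% of product.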